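**Retrosynthetic overview**
1. Radermachol ⇒ a tetracyclic naphthalene-1,4-diol diketone + 3-methylbut-2-enoyl chloride. The furan (its O–C2 and C2–C3 bonds) is closed last by O-acylation, O→C acyl transfer and cyclodehydration.
2. The six-membered ring that carries the C=O and is fused to the furan ⇒ the five-membered ring of an indane-1,3-dione. One acyl carbon moves from a spiro carbon to the neighbouring CH2 (retro-Claisen/Dieckmann, 5→6), which turns a spiro tetraketone into the fused, aromatised tetracycle.
3. Spiro tetraketone ⇒ indane-1,3-dione + 1,2-bis(bromoacetyl)benzene. A double C-alkylation closes the seven-membered ring, and both events run in one flask. The dibromide comes from 1,2-diacetylbenzene.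
4. Enabling feature: the carbon shared by the furan, the six- and the seven-membered ring is, in the precursor, a non-enolisable spiro carbon. It sits between two equivalent strained five-ring C=O groups and two equivalent enolisable CH2C(=O)Ar groups. The 1,4-dioxygenated ring made by the shift can aromatise, and its free OH ends up next to the remaining CH2, where the furan is needed.
5. Ring order: seven-membered ring (spiro) → six-membered ring (by expansion of the five-membered one) → furan. Both benzo rings are bought.

Key step: step 2

Remark: radermachol has no stereocentre and is achiral, so no enantiocontrol is needed. The O–H···O chelate is written in the given enol/ketone form, which is a proton-shift tautomer of the naphthol/aryl ketone form that the last step delivers.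

Step 1
Reactants: 1 o-diacetylbenzene (1,2-diacetylbenzene)
Product: 2 o-bis(bromoacetyl)benzene (1,2-bis(bromoacetyl)benzene)
Conditions: Br2 (2.0 equiv), AcOH–CHCl3, HBr (cat.), 0 °C to rt
Reagents that add atoms: bromine, BrBr
Why: Acid-catalysed α-bromination of an aryl methyl ketone through its enol should stop at one bromine per acetyl group, because the first bromine slows further enolisation.

Step 2
Reactants: 2 o-bis(bromoacetyl)benzene; 3 indane-1,3-dione
Product: 6 tetracyclic diol-dione (7,12-dihydroxy-6H-benzo[4,5]cyclohepta[1,2-b]naphthalene-5,13-dione), via spiro tetraketone 4 (not isolated), via ring-opened keto ester 5 (not isolated)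
Conditions: K2CO3 (3 equiv), NaI (cat.), DMF, 0.01 M, slow co-addition of 2 and 3, rt, Ar; then NaOMe (6 equiv), MeOH, 60 °C; then 1 M HCl, 0 °C
Reagents that add atoms: none
Why: Proposed new method: the soft C2 enolate of 3 is C-alkylated by both bromoacetyl arms of 2 (two SN2 steps) to the C2v-symmetric spiro tetraketone 4, methoxide then adds to one of its two equivalent strained five-ring carbonyls, retro-Claisen cleavage of the C(=O)–C(spiro) bond gives keto ester 5, and the enolate of a neighbouring ring CH2 attacks the freed benzoate and expels methoxide, so that the acyl carbon has moved from the spiro carbon to the adjacent carbon and the five-membered ring has become the six-membered one. The closest known reaction types are the Gabriel–Colman rearrangement of phthalimidoacetates and the alkoxide-induced ring enlargement of 2-alkyl-2-(alkoxycarbonylmethyl)indane-1,3-diones to 1,4-dihydroxy-2-naphthoates; new here are the ketone enolate as acyl acceptor, the spiro-to-fused transposition and the coupling with the spiro-annulation in one flask. The seven-membered ring closes 7-exo-tet (second alkylation, pre-organised by the ortho-phenylene unit and two sp2 carbonyl carbons) and the six-membered ring closes 6-exo-trig (Dieckmann-type acylation). No stereocentre is created, since 4 and 5 each have a mirror plane and 6 is planar. Site selectivity needs no control because the two carbonyls and the two CH2 groups of 4 are symmetry-equivalent, re-closure of 5 to the five-membered ring is reversible, and only the six-ring triketone can tautomerise to the naphthalene-1,4-diolate, which is the irreversible sink. C- over O-alkylation is secured by the soft bromoketone/iodide pair and by the nine-membered ring that O-attack would need, the two stages are separated so that the nucleophilic diolate never meets 2, and a nucleophilic alkoxide rather than a hindered base is used so that retro-Claisen opening outruns retro-Michael opening of the seven-membered 1,5-diketone.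

Step 3
Reactants: 6 tetracyclic diol-dione; 7 3-methylbut-2-enoyl chloride
Product: 10 radermachol, via O-senecioyl ester 8 (not isolated), via C-acyl triketone 9 (not isolated)
Conditions: K2CO3 (4 equiv), MeCN, Ar, 0 °C (addition of 7, 1.05 equiv) to 70 °C; then 2 M HCl–THF, 40 °C
Reagents that add atoms: 3-methylbut-2-enoyl chloride (7), CC(C)=CC(Cl)=O
Why: The non-chelated 7-OH is acylated first (the 12-OH is locked in an O–H···O=C chelate), the CH2 that is both benzylic and α to the aryl ketone then takes over the acyl group through a five-membered tetrahedral intermediate (Baker–Venkataraman-type O→C transfer), and the resulting o-hydroxyaryl 1,3-diketone closes 5-exo-trig on the enone carbonyl and loses water to the aromatic furan (Paal–Knorr-type cyclodehydration), the alternative closure on the ring ketone being impossible because it would give a bridged furan.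

**Compound list**
1 | 1,2-diacetylbenzene | CC(=O)c1ccccc1C(C)=O | starting material
2 | 1,2-bis(bromoacetyl)benzene | O=C(CBr)c1ccccc1C(=O)CBr | intermediate
3 | indane-1,3-dione | O=C1CC(=O)c2ccccc12 | starting material
4 | spiro[benzo[7]annulene-7,2'-indene]-1',3',5,9(6H,8H)-tetraone (spiro tetraketone, achiral) | O=C1c2ccccc2C(=O)C13CC(=O)c1ccccc1C(=O)C3 | intermediate
5 | methyl 2-[(5,9-dioxo-6,7,8,9-tetrahydro-5H-benzo[7]annulen-7-yl)carbonyl]benzoate (ring-opened keto ester, achiral) | COC(=O)c1ccccc1C(=O)C1CC(=O)c2ccccc2C(=O)C1 | intermediate
6 | 7,12-dihydroxy-6H-benzo[4,5]cyclohepta[1,2-b]naphthalene-5,13-dione (naphthalene-1,4-diol whose C2 aroyl C=O and C3 CH2C(=O) group are tied to the ortho positions of one benzene ring) | O=C1Cc2c(O)c3ccccc3c(O)c2C(=O)c2ccccc12 | intermediate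
7 | 3-methylbut-2-enoyl chloride (senecioyl chloride) | CC(C)=CC(Cl)=O | starting material
8 | 12-hydroxy-5,13-dioxo-6,13-dihydro-5H-benzo[4,5]cyclohepta[1,2-b]naphthalen-7-yl 3-methylbut-2-enoate (O-senecioyl ester) | CC(C)=CC(=O)Oc1c2CC(=O)c3ccccc3C(=O)c2c(O)c2ccccc12 | intermediate
9 | 7,12-dihydroxy-6-(3-methylbut-2-enoyl)-6H-benzo[4,5]cyclohepta[1,2-b]naphthalene-5,13-dione (C-acyl triketone; racemic, configurationally labile centre that is lost in the furan) | CC(C)=CC(=O)C1C(=O)c2ccccc2C(=O)c2c(O)c3ccccc3c(O)c21 | intermediate
10 | radermachol (achiral) | CC(C)=Cc1oc2c3c(c(O)c4ccccc4c(=O)c13)C(=O)c1ccccc1-2 | target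

Total step count: 3. Longest linear sequence: 3 (1 → 2 → 6 → 10).

**Steps most likely to fail**

Step 2 (labelled step).
- **Risk:** The second alkylation may lose to intermolecular alkylation, or to attack of the enolate on the bromoacetyl carbonyl followed by epoxide closure. In the alkoxide stage, retro-Michael opening of the seven-membered 1,5-diketone or saponification of the ester may drain material before the six-membered ring closes.
- **Fallback (known chemistry only):** It sets out from 2 and 3 and comes back at 6. The one-flask rearrangement is replaced by three isolated textbook reactions. The ring enlargement then becomes a separate ring opening followed by a kinetically controlled ring closure, not an equilibration.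
- The double C-alkylation is stopped after the carbonate stage and spiro tetraketone 4 is isolated by crystallisation.
- 4 is opened with catalytic NaOMe in MeOH at 0 °C (retro-Claisen cleavage of a non-enolisable 1,3-diketone) and keto ester 5 is isolated.
- 5 is closed with NaH in THF (intramolecular Claisen condensation of a ketone enolate with an aryl ester) under aprotic conditions. Acidic work-up should then give 6.

Step 3.
- **Risk:** Acylation at the chelated hydroxyl; base-induced loss of conjugation of the senecioyl unit through a dienolate or vinylketene; oxa-Michael closure of the 1,3-diketone enol onto the β,β-dimethyl enone; air oxidation of the hydroquinone.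
- **Fallback:** It sets out from 6 and comes back at 10. The side chain is brought in saturated and the alkene is made last.
- The same acylation/acyl transfer/cyclodehydration with 3-methylbutanoyl chloride should give the 2-isobutyl analogue of radermachol F1.
- Wohl–Ziegler bromination (NBS, AIBN, PhCF3, reflux) at the CH2 next to the furan should give the racemic furfurylic bromide F2.
- E2 elimination with DBU, for which only the CHMe2 hydrogen is available, should give 10.

Step 1.
- **Risk:** Over-bromination, and acid-catalysed intramolecular aldol condensation between the two ortho acetyl groups.
- **Fallback:** It sets out from 1 and comes back at 2. Enolisation and halogenation are separated.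
- TMSOTf/Et3N in CH2Cl2 at 0 °C should give 1,2-bis[1-(trimethylsilyloxy)vinyl]benzene F3.
- F3 is then brominated with NBS (2 equiv) in THF at −78 to 0 °C under essentially neutral conditions to give 2.

**Further compounds**
F0 | step 2 | none | none
F1 | step 3 | 2-isobutyl analogue of radermachol (side-chain dihydro compound) | CC(C)Cc1oc2c3c(c(O)c4ccccc4c(=O)c13)C(=O)c1ccccc1-2
F2 | step 3 | 2-(1-bromo-2-methylpropyl) analogue of radermachol (racemic furfurylic bromide) | CC(C)C(Br)c1oc2c3c(c(O)c4ccccc4c(=O)c13)C(=O)c1ccccc1-2
F3 | step 1 | 1,2-bis[1-(trimethylsilyloxy)vinyl]benzene | C=C(O[Si](C)(C)C)c1ccccc1C(=C)O[Si](C)(C)C
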